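In the closed, stirred vessel called south, which is the flask asked about, the product stops climbing. Its last three readings, from 120 h to 192 h, average 31.7%, give or take 0.87 percentage points.

| flask | starting material | reagent | free catalyst | impurity | remark | time |
|---|---|---|---|---|---|---|
| south | 0.20 M | 0.21 M | 0.20 mM | 60 µM | the very flask that is asked about, followed so far |  |
| west | 0.20 M | 0.21 M | 0.20 mM | 90 µM | run made earlier |  |
| flask | 0.20 M | 0.210 M | 0.20 mM | 60 µM |  | 8.0 d |

| run | time / h | product / % | starting material / % |
|---|---|---|---|
| south | 30.0 | 23 | 77 |
| south | 60.0 | 29 | 73 |
| south | 72.0 | 29 | 72 |
| south | 120 | 33 | 67 |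
| south | 144 | 32 | 70 |
| south | 192 | 30 | 68 |
| west | 1.50 | 5 | 97 |
| west | 2.50 | 4 | 96 |
| west | 4.00 | 5 | 95 |
| west | 6.00 | 10 | 90 |
| west | 10.0 | 12 | 86 |
| west | 15.0 | 16 | 87 |
| west | 20.0 | 19 | 83 |

(readings scatter by 1.5 percentage points)

- green: change nothing and wait 15 d more
- amber: at 8.0 d take out 90% of the product then present, then wait 15 d
- red: at 8.0 d add free catalyst, 50.0% of the amount charged, then wait 15 d
- grey: at 8.0 d add reagent, 50.0% of the amount charged, then wait 15 d

- what is taken out of product is counted as made
- additions bring no volume worth counting

- product, in percent of the starting material first charged, at 8.0 d
- the option that brings most further product ("none" if no option brings more than 2 percentage points) (green / amber / red / grey / none)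
- product present, with what was taken out counted in, in percent of the starting material first charged, after green
- product present, with what was taken out counted in, in percent of the starting material first charged, after red

We do not read from these readings whether the catalyst has died or an equilibrium stands, but we reckon on a dying catalyst, and that is our assumption. We also assume that each impurity takes one free catalyst at once, so south keeps 140 µM of working catalyst. Green then adds nothing to 31.7%, and amber and grey do nothing for a dead catalyst. Red adds 100 µM, and the impurity, charged at less than the catalyst, is assumed gone by then.

A first guess freezes the turnover number, the product per surviving catalyst, and red then adds 23 points. That is the weak link, because the new catalyst meets 68.3% of the starting material, not a full charge. So we reforge it. With reagent at 1.05 equivalents, the two partners fall nearly together, and if the rate goes with catalyst, c(starting material) and c(reagent), and if we assume that each surviving catalyst works equally long, the odds c(product)/c(starting material) grow in step with the amount of surviving catalyst. South's odds are 0.463, which makes the reach, the odds gained per amount of surviving catalyst, 3.31 mM⁻¹. Red's dose lifts the odds to 0.794, so we commit to 44.3% after red, and red as best.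

The forecast gives 31% at 8.0 d, 31% after green, 31% after red, and amber as best, so it parts from our reckoning on red and on the best option, on the ground that “Waiting or adding catalyst gains nothing”.

The flask gives 31.1% at 8.0 d and 31.2% after green. Red is best at 38.7%, a gain of 7.6 points, against 0.065 points for amber and 0.059 points for grey. Our 44.3% stood 5.6 points above it.

    starting material + free catalyst ⇌ catalyst intermediate A (K = 4.90 L mol⁻¹, k = 290 L mol⁻¹ h⁻¹)
    catalyst intermediate B ⇌ free catalyst + product (K = 0.260 M, k = 13000 h⁻¹)
    reagent + catalyst intermediate A ⇌ catalyst intermediate B (K = 4.90 L mol⁻¹, k = 610 L mol⁻¹ h⁻¹)
    free catalyst → spent catalyst A (k = 0.0530 h⁻¹)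
    free catalyst + impurity → spent catalyst B (k = 18000 L mol⁻¹ h⁻¹)

Now take the neighbouring flask, charged with 80.0 µM of free catalyst and the same impurity. Taking one free catalyst per impurity leaves 20.0 µM surviving there, the reach turns that into odds of 0.0662 and so 6.21% product, and after 192 h that flask gives 6.93%.

The numbers in the tables come from a simulation for substances that don't exist, noise included.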